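**Retrosynthetic overview**

1. Target 17 ⇐ desilylation/acetylation at C2 of 15; the lactone, the C8 acetate and C6 come together from an Evans–Tishchenko reduction of the β-hydroxy ketone 13.
2. 13 ⇐ chelation-controlled dianion aldol of hydroxy enone 11 with ethyl 3-chloropyruvate 12 (C7–C11 bond, chlorohydrin in place).
3. 11 ⇐ Noyori mono-hydrogenation of the ten-membered 1,3-dione 10 ⇐ two-carbon ring expansion (dichloroketene [2+2], then retro-aldol) of cyclooctadienone 7.
4. 7 ⇐ C2-symmetric cyclooctadienedione 5, whose symmetry is broken by a CBS mono-reduction that sets C2.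
5. 5 ⇐ twofold one-carbon ring expansion (dibromocarbene) of the Birch diene of arene 1. Ring order: six-membered arene → eight → ten → γ-lactone last; both Z ring olefins are made cis inside the eight-membered ring and never touched again.

Assumption: arene 1 and ethyl 3-chloro-2-oxopropanoate 12 are taken as catalogue chemicals.

Skeleton numbering used in the text: ring C1–C10 with C1=C10(Me), C2–O, C4(Me)=C5, C6–O (lactone), C7, C8–O; C11 = C(OH), C12 = lactone C=O, C13 = CH2Cl. The target is 2S,6R,7R,8R,11S, 1(10)Z,4Z.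

**Step 1**
Reactants: 1 1,4-dimethoxy-2,5-dimethylbenzene
Product: 2 1,4-dimethoxy-2,5-dimethylcyclohexa-1,4-diene
Conditions: Li, NH3(l), THF, t-BuOH, −78 to −33 °C; NH4Cl
Reagents that add atoms: none
Why: Birch reduction, in which the radical anion of the electron-rich arene is protonated at the two unsubstituted positions so that both methoxy and both methyl groups stay on the double bonds of the symmetric 1,4-diene.

**Step 2**
Reactants: 2 1,4-dimethoxy-2,5-dimethylcyclohexa-1,4-diene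
Product: 4 (2E,6E)-2,6-dibromo-3,7-dimethylcycloocta-2,6-diene-1,5-dione, via bis(dibromocyclopropane) adduct 3 (not isolated)
Conditions: CHBr3, KOt-Bu, pentane, −20 °C to rt; then AgNO3, acetone–H2O, rt
Reagents that add atoms: bromoform, BrC(Br)Br; water, O
Why: Twofold dibromocarbene cyclopropanation of the two enol-ether double bonds followed by silver-assisted disrotatory cyclopropyl-to-allyl cation opening and capture by water is a double one-carbon ring expansion (six to eight members) that places each new C(Br)=C(Me) bond cis within the ring.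

**Step 3**
Reactants: 4 (2E,6E)-2,6-dibromo-3,7-dimethylcycloocta-2,6-diene-1,5-dione
Product: 5 (2Z,6Z)-3,7-dimethylcycloocta-2,6-diene-1,5-dione
Conditions: Bu3SnH (2.2 equiv), Pd(PPh3)4 (3 mol %), THF, rt
Reagents that add atoms: none
Why: Palladium-catalysed hydrodebromination (oxidative addition of zerovalent palladium into the activated vinylic C–Br bond, hydride transfer from tin, reductive elimination) runs under neutral conditions that spare the acidic C2-symmetric dione.

**Step 4**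
Reactants: 5 (2Z,6Z)-3,7-dimethylcycloocta-2,6-diene-1,5-dione
Product: 6 (2Z,5S,6Z)-5-hydroxy-3,7-dimethylcycloocta-2,6-dien-1-one
Conditions: (R)-2-methyl-CBS-oxazaborolidine (20 mol %), catecholborane (0.9 equiv), toluene, −78 °C; H2O
Reagents that add atoms: none
Why: Corey–Bakshi–Shibata reduction, in which the two carbonyls of 5 are homotopic so mono-reduction breaks the symmetry without a site-selectivity problem, and the (R)-catalyst (alkenyl side as the large group) sets the S carbinol that becomes C2; the reaction is stopped near 60 % conversion and 5 is recycled.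

**Step 5**
Reactants: 6 (2Z,5S,6Z)-5-hydroxy-3,7-dimethylcycloocta-2,6-dien-1-one
Product: 7 (2Z,5S,6Z)-5-[(tert-butyldimethylsilyl)oxy]-3,7-dimethylcycloocta-2,6-dien-1-one
Conditions: TBSCl, imidazole, DMF, rt
Reagents that add atoms: tert-butyldimethylsilyl chloride, CC(C)(C)[Si](C)(C)Cl
Why: Standard silylation of the secondary allylic alcohol, giving an ether that is a poor leaving group and survives the enolate, zinc and hydrogenation steps.

**Step 6**
Reactants: 7 (2Z,5S,6Z)-5-[(tert-butyldimethylsilyl)oxy]-3,7-dimethylcycloocta-2,6-dien-1-one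
Product: 8 (1S,2Z,4E,6Z)-1-[(tert-butyldimethylsilyl)oxy]-3,7-dimethyl-5-[(trimethylsilyl)oxy]cycloocta-2,4,6-triene
Conditions: LiN(i-Pr)2 (1.1 equiv), THF, −78 °C; TMSCl, −78 to 0 °C; used cold and at once
Reagents that add atoms: trimethylsilyl chloride, C[Si](C)(C)Cl
Why: Kinetic deprotonation of the enone at the doubly activated (α′ and allylic) C9–H followed by O-silylation gives the cross-conjugated silyl dienol ether regioselectively.

**Step 7**
Reactants: 8 (1S,2Z,4E,6Z)-1-[(tert-butyldimethylsilyl)oxy]-3,7-dimethyl-5-[(trimethylsilyl)oxy]cycloocta-2,4,6-triene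
Product: 10 (4Z,7S,8Z)-7-[(tert-butyldimethylsilyl)oxy]-5,9-dimethylcyclodeca-4,8-diene-1,3-dione, via dichlorocyclobutanone cycloadduct 9 (not isolated)
Conditions: Cl3CCOCl, zinc–copper couple (excess), Et2O–DME, 0 °C to rt; then AcOH–H2O, rt
Reagents that add atoms: trichloroacetyl chloride, ClC(Cl)(Cl)C(Cl)=O
Why: Dichloroketene [2+2] cycloaddition to the silyl enol ether (CCl2 to the oxygenated C6, carbonyl carbon to C9), zinc dechlorination and desilylative retro-aldol cleavage of the ring-fusion bond is the established two-carbon ring expansion of cyclic ketones to 1,3-diones, here favoured by cyclobutane strain and the allylic C9 carbanion, and it leaves C2 and both cis olefins untouched.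

**Step 8**
Reactants: 10 (4Z,7S,8Z)-7-[(tert-butyldimethylsilyl)oxy]-5,9-dimethylcyclodeca-4,8-diene-1,3-dione
Product: 11 (2Z,5S,6Z,9R)-5-[(tert-butyldimethylsilyl)oxy]-9-hydroxy-3,7-dimethylcyclodeca-2,6-dien-1-one
Conditions: H2 (50 atm), RuCl2[(R)-BINAP] (1 mol %), MeOH–CH2Cl2, 30 °C, stopped after 1 equiv H2
Reagents that add atoms: none
Why: Noyori asymmetric hydrogenation of a β-diketone, in which the C6 carbonyl chelates ruthenium and the more electrophilic non-conjugated C8 ketone is reduced first, (R)-BINAP giving the 8R carbinol in the same sense as (R)-3-hydroxybutanoate from acetoacetate.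

**Step 9**
Reactants: 11 (2Z,5S,6Z,9R)-5-[(tert-butyldimethylsilyl)oxy]-9-hydroxy-3,7-dimethylcyclodeca-2,6-dien-1-one; 12 ethyl 3-chloro-2-oxopropanoate
Product: 13 ethyl (2S)-2-[(1S,3Z,6S,7Z,10R)-6-[(tert-butyldimethylsilyl)oxy]-10-hydroxy-4,8-dimethyl-2-oxocyclodeca-3,7-dien-1-yl]-3-chloro-2-hydroxypropanoate
Conditions: LiN(i-Pr)2 (2.2 equiv), THF, −78 °C; 12, −78 °C; AcOH, −78 °C
Reagents that add atoms: none
Why: Alkoxide-directed deprotonation gives the lithium-chelated C6–C7 enolate (Fráter–Seebach-type dianion), which adds to the very electrophilic keto group of 12 through a closed Zimmerman–Traxler aldol transition state from the face opposite C9, so C11 ends cis to the C8 oxygen, while the ester, held by the alkoxide lithium, sits equatorial and CH2Cl axial, which is expected to give 11S; the cold acidic quench prevents retro-aldol, epoxide closure and lactonisation.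

**Step 10**
Reactants: 13 ethyl (2S)-2-[(1S,3Z,6S,7Z,10R)-6-[(tert-butyldimethylsilyl)oxy]-10-hydroxy-4,8-dimethyl-2-oxocyclodeca-3,7-dien-1-yl]-3-chloro-2-hydroxypropanoate
Product: 15 (3S,3aR,4R,6Z,8S,10Z,11aR)-8-[(tert-butyldimethylsilyl)oxy]-3-(chloromethyl)-3-hydroxy-6,10-dimethyl-2-oxo-2,3,3a,4,5,8,9,11a-octahydrocyclodeca[b]furan-4-yl acetate, via hydroxy ester 14 (not isolated)
Conditions: MeCHO (8 equiv), SmI2 (0.3 equiv), THF, −10 °C; then PPTS, toluene, 50 °C
Reagents that add atoms: acetaldehyde, CC=O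
Why: Evans–Tishchenko reduction, in which the acetaldehyde hemiacetal at the C8 hydroxyl, held on trivalent samarium, delivers hydride intramolecularly to C6 cis to the C8 oxygen (6R) and leaves C8 as its acetate, so that only the new C6 hydroxyl is free to close the trans-fused γ-lactone onto the ethyl ester.

**Step 11**
Reactants: 15 (3S,3aR,4R,6Z,8S,10Z,11aR)-8-[(tert-butyldimethylsilyl)oxy]-3-(chloromethyl)-3-hydroxy-6,10-dimethyl-2-oxo-2,3,3a,4,5,8,9,11a-octahydrocyclodeca[b]furan-4-yl acetate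
Product: 17 (3S,3aR,4R,6Z,8S,10Z,11aR)-3-(chloromethyl)-3-hydroxy-6,10-dimethyl-2-oxo-2,3,3a,4,5,8,9,11a-octahydrocyclodeca[b]furan-4,8-diyl diacetate, via allylic alcohol 16 (not isolated)
Conditions: HF·pyridine, THF, 0 °C to rt; then pyridine, Ac2O, rt
Reagents that add atoms: acetic anhydride, CC(=O)OC(C)=O
Why: Buffered HF·pyridine desilylation leaves chlorohydrin, lactone and acetate intact, and Ac2O/pyridine without DMAP acetylates the secondary allylic C2 hydroxyl but not the hindered tertiary C11 hydroxyl.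

**Compound list**

1 | 1,4-dimethoxy-2,5-dimethylbenzene | COc1cc(C)c(OC)cc1C | starting material
2 | 1,4-dimethoxy-2,5-dimethylcyclohexa-1,4-diene | COC1=C(C)CC(OC)=C(C)C1 | intermediate
3 | 4,4,8,8-tetrabromo-1,5-dimethoxy-3,7-dimethyltricyclo[5.1.0.0(3,5)]octane (cis and trans bis-adducts) | COC12CC3(C)C(Br)(Br)C3(OC)CC1(C)C2(Br)Br | intermediate (not isolated)
4 | (2E,6E)-2,6-dibromo-3,7-dimethylcycloocta-2,6-diene-1,5-dione (ring bonds cis at both olefins) | O=C1/C(Br)=C(/C)CC(=O)/C(Br)=C(/C)C1 | intermediate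
5 | (2Z,6Z)-3,7-dimethylcycloocta-2,6-diene-1,5-dione | O=C1/C=C(/C)CC(=O)/C=C(/C)C1 | intermediate
6 | (2Z,5S,6Z)-5-hydroxy-3,7-dimethylcycloocta-2,6-dien-1-one | O[C@@H]1/C=C(/C)CC(=O)/C=C(/C)C1 | intermediate
7 | (2Z,5S,6Z)-5-[(tert-butyldimethylsilyl)oxy]-3,7-dimethylcycloocta-2,6-dien-1-one | CC(C)(C)[Si](C)(C)O[C@@H]1/C=C(/C)CC(=O)/C=C(/C)C1 | intermediate
8 | (1S,2Z,4E,6Z)-1-[(tert-butyldimethylsilyl)oxy]-3,7-dimethyl-5-[(trimethylsilyl)oxy]cycloocta-2,4,6-triene | CC(C)(C)[Si](C)(C)O[C@@H]1/C=C(/C)\C=C(O[Si](C)(C)C)/C=C(/C)C1 | intermediate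
9 | (2Z,5S,6Z)-5-[(tert-butyldimethylsilyl)oxy]-10,10-dichloro-3,7-dimethyl-1-[(trimethylsilyl)oxy]bicyclo[6.2.0]deca-2,6-dien-9-one (cis-fused, both ring-fusion diastereomers) | CC(C)(C)[Si](C)(C)O[C@@H]1/C=C(/C)C2C(=O)C(Cl)(Cl)C2(O[Si](C)(C)C)/C=C(/C)C1 | intermediate (not isolated)
10 | (4Z,7S,8Z)-7-[(tert-butyldimethylsilyl)oxy]-5,9-dimethylcyclodeca-4,8-diene-1,3-dione | CC(C)(C)[Si](C)(C)O[C@@H]1/C=C(/C)CC(=O)CC(=O)/C=C(/C)C1 | intermediate
11 | (2Z,5S,6Z,9R)-5-[(tert-butyldimethylsilyl)oxy]-9-hydroxy-3,7-dimethylcyclodeca-2,6-dien-1-one | CC(C)(C)[Si](C)(C)O[C@@H]1/C=C(/C)C[C@@H](O)CC(=O)/C=C(/C)C1 | intermediate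
12 | ethyl 3-chloro-2-oxopropanoate | O=C(CCl)C(=O)OCC | starting material
13 | ethyl (2S)-2-[(1S,3Z,6S,7Z,10R)-6-[(tert-butyldimethylsilyl)oxy]-10-hydroxy-4,8-dimethyl-2-oxocyclodeca-3,7-dien-1-yl]-3-chloro-2-hydroxypropanoate | CC(C)(C)[Si](C)(C)O[C@@H]1/C=C(/C)C[C@@H](O)[C@@H]([C@@](O)(CCl)C(=O)OCC)C(=O)/C=C(/C)C1 | intermediate
14 | ethyl (2S)-2-[(1S,2R,3Z,6S,7Z,10R)-10-(acetyloxy)-6-[(tert-butyldimethylsilyl)oxy]-2-hydroxy-4,8-dimethylcyclodeca-3,7-dien-1-yl]-3-chloro-2-hydroxypropanoate | CC(C)(C)[Si](C)(C)O[C@@H]1/C=C(/C)C[C@@H](OC(C)=O)[C@@H]([C@@](O)(CCl)C(=O)OCC)[C@H](O)/C=C(/C)C1 | intermediate (not isolated)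
15 | (3S,3aR,4R,6Z,8S,10Z,11aR)-8-[(tert-butyldimethylsilyl)oxy]-3-(chloromethyl)-3-hydroxy-6,10-dimethyl-2-oxo-2,3,3a,4,5,8,9,11a-octahydrocyclodeca[b]furan-4-yl acetate | CC(C)(C)[Si](C)(C)O[C@@H]1/C=C(/C)C[C@@H](OC(C)=O)[C@@H]2[C@@H](/C=C(/C)C1)OC(=O)[C@]2(O)CCl | intermediate
16 | (3S,3aR,4R,6Z,8S,10Z,11aR)-3-(chloromethyl)-3,8-dihydroxy-6,10-dimethyl-2-oxo-2,3,3a,4,5,8,9,11a-octahydrocyclodeca[b]furan-4-yl acetate | O[C@@H]1/C=C(/C)C[C@@H](OC(C)=O)[C@@H]2[C@@H](/C=C(/C)C1)OC(=O)[C@]2(O)CCl | intermediate (not isolated)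
17 | (3S,3aR,4R,6Z,8S,10Z,11aR)-3-(chloromethyl)-3-hydroxy-6,10-dimethyl-2-oxo-2,3,3a,4,5,8,9,11a-octahydrocyclodeca[b]furan-4,8-diyl diacetate | CC(=O)O[C@@H]1/C=C(/C)C[C@@H](OC(C)=O)[C@@H]2[C@@H](/C=C(/C)C1)OC(=O)[C@]2(O)CCl | target

**Step count**

Total: 11 steps. Longest linear sequence: 11 steps (fully linear from 1; 12 is used as bought).

**Three steps most likely to fail, with fallbacks**

Step 7 (ring expansion). Dichloroketene may attack the conjugated silyloxy triene at the wrong double bond, or the triene may electrocyclise before it is trapped. The fallback sets out from 7 and comes back at 11, so it also bypasses step 8. CeCl3-mediated addition of vinylmagnesium bromide to 7 gives the vinyl carbinol F1. Its potassium alkoxide (KH, 18-crown-6, THF) undergoes the alkoxide-accelerated [1,3] shift of the allylic C9 from C6 to the vinyl terminus (Thies-type two-carbon ring expansion) to give the cyclodecadienone F2. Aerobic dehydrogenation (Pd(O2CCF3)2, DMSO, O2) gives the cross-conjugated trienone F3. Copper-catalysed conjugate borylation at the less substituted enone (CuCl, NaOt-Bu, a Josiphos ligand of the enantiomer that gives 8R, B2pin2, MeOH) gives the boronate F4, which is oxidised in the same flask with NaBO3 to 11.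

Step 8 (mono-hydrogenation). The reaction may not stop cleanly at the hydroxy ketone. The fallback sets out from 10 and comes back at 11. The same hydrogenation is run to completion (100 atm, 50 °C) to the anti-diol F5, in which the catalyst sets both carbinols. MnO2 in CH2Cl2 then oxidises only the allylic C6 hydroxyl and returns 11.

Step 9 (aldol). Proton transfer to the enolisable chloropyruvate, retro-aldol, or the wrong configuration at C11 would each sink this step. The fallback sets out from 11 and comes back at 15, building C11 last under substrate control. The same dianion is alkylated with ethyl iodoacetate to give the keto ester F6 (chelation-controlled, Fráter–Seebach sense). Me4NBH(OAc)3 in MeCN–AcOH reduces C6 to the alcohol trans to the C8 hydroxyl, and PPTS closes the trans-fused 6,12-lactone F7 (the 8,12-isomer, if formed, equilibrates under the same acid). LiN(i-Pr)2 (3.3 equiv) followed by Me2N=CH2+ I− gives the Mannich base F8, which is not isolated but quaternised with MeI and eliminated with NaHCO3 to the α-methylene lactone F9. Weitz–Scheffer epoxidation (t-BuOOH, DBU) delivers oxygen from the H7 face, anti to the C8 substituent, to give the 11,13-epoxide F10. LiCl–AcOH in THF opens it at the primary C13 to the chlorohydrin F11, and Ac2O–pyridine acetylates the C8 hydroxyl to return 15.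

**Further compounds**

F1 | step 7 | (2Z,5S,6Z)-5-[(tert-butyldimethylsilyl)oxy]-1-ethenyl-3,7-dimethylcycloocta-2,6-dien-1-ol (both C1 epimers) | CC(C)(C)[Si](C)(C)O[C@@H]1/C=C(/C)CC(O)(C=C)/C=C(/C)C1
F2 | step 7 | (2Z,5S,6Z)-5-[(tert-butyldimethylsilyl)oxy]-3,7-dimethylcyclodeca-2,6-dien-1-one | CC(C)(C)[Si](C)(C)O[C@@H]1/C=C(/C)CCCC(=O)/C=C(/C)C1
F3 | step 7 | (2Z,5S,6Z,9Z)-5-[(tert-butyldimethylsilyl)oxy]-3,7-dimethylcyclodeca-2,6,9-trien-1-one | CC(C)(C)[Si](C)(C)O[C@@H]1/C=C(/C)C/C=C\C(=O)/C=C(/C)C1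
F4 | step 7 | (2Z,5S,6Z,9R)-5-[(tert-butyldimethylsilyl)oxy]-3,7-dimethyl-9-(4,4,5,5-tetramethyl-1,3,2-dioxaborolan-2-yl)cyclodeca-2,6-dien-1-one | CC(C)(C)[Si](C)(C)O[C@@H]1/C=C(/C)C[C@@H](B2OC(C)(C)C(C)(C)O2)CC(=O)/C=C(/C)C1
F5 | step 8 | (1R,3S,4Z,7S,8Z)-7-[(tert-butyldimethylsilyl)oxy]-5,9-dimethylcyclodeca-4,8-diene-1,3-diol (anti diol) | CC(C)(C)[Si](C)(C)O[C@@H]1/C=C(/C)C[C@@H](O)C[C@H](O)/C=C(/C)C1
F6 | step 9 | keto ester: 11 carrying CH2CO2Et at C7, cis to the C8 hydroxyl | CC(C)(C)[Si](C)(C)O[C@@H]1/C=C(/C)C[C@@H](O)[C@@H](CC(=O)OCC)C(=O)/C=C(/C)C1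
F7 | step 9 | trans-fused 6,12-lactone with free C8 hydroxyl, C2 silyl ether and CH2 at C11 | CC(C)(C)[Si](C)(C)O[C@@H]1/C=C(/C)C[C@@H](O)[C@H]2CC(=O)O[C@@H]2/C=C(/C)C1
F8 | step 9 | Mannich base: F7 with CH2NMe2 at C11 (both C11 epimers) | CC(C)(C)[Si](C)(C)O[C@@H]1/C=C(/C)C[C@@H](O)[C@H]2C(CN(C)C)C(=O)O[C@@H]2/C=C(/C)C1
F9 | step 9 | α-methylene lactone: F7 with C11=CH2 | CC(C)(C)[Si](C)(C)O[C@@H]1/C=C(/C)C[C@@H](O)[C@H]2C(=C)C(=O)O[C@@H]2/C=C(/C)C1
F10 | step 9 | 11,13-epoxide of F9 with the epoxide oxygen on the H7 face | CC(C)(C)[Si](C)(C)O[C@@H]1/C=C(/C)C[C@@H](O)[C@H]2[C@@]3(CO3)C(=O)O[C@@H]2/C=C(/C)C1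
F11 | step 9 | chlorohydrin: 15 with a free C8 hydroxyl in place of the acetate | CC(C)(C)[Si](C)(C)O[C@@H]1/C=C(/C)C[C@@H](O)[C@H]2[C@@](O)(CCl)C(=O)O[C@@H]2/C=C(/C)C1
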